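**Retrosynthetic overview**
- The target comes from a fully assembled ent-halim-1(10)-ene triol by 14,15-diacetylation and late oxidation of a protected C18 hydroxymethyl group to the acid.
- Ring A (C1–C4) is closed last by an intermolecular Diels–Alder reaction between a ring-B 1-vinylcyclohexene (C2=C1–C10=C5) and a 2-(alkoxymethyl)acrolein. This sets C4, C5 and the Δ1(10) alkene; the endo formyl group becomes the C19 methyl.
- Key C9–C11 bond: intermolecular Mukaiyama–Michael addition of a ring-B silyl enol ether to a glycerate-derived chiral vinyl ketone. It joins the ring fragment to the side-chain fragment and creates the C9 quaternary centre.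
- C8 comes from a copper-catalysed asymmetric conjugate methylation of 2-methylcyclohex-2-enone, C14 from methyl (S)-glycerate acetonide, and C13 from a chelation-controlled MeMgBr addition.
- Ring order: ring B is the purchased carbocycle and is functionalised first; ring A is formed second by the cycloaddition.

Assumption: bicyclic compounds carry halimane numbering (C18 = acid carbon, C19 = C4 methyl, C17 = C8 methyl, C20 = C9 methyl, C16 = C13 methyl), and the phosphoramidite antipode in step 3 is taken to be the one that gives the 3R adduct (its mirror image is used if the sense is opposite).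

**Route**

Step 1
Reactants: 1 methyl (4S)-2,2-dimethyl-1,3-dioxolane-4-carboxylate
Product: 2 (4S)-N-methoxy-N,2,2-trimethyl-1,3-dioxolane-4-carboxamide
Conditions: MeNH(OMe)·HCl, iPrMgCl, THF, −20 °C
Reagents that add atoms: N,O-dimethylhydroxylamine hydrochloride, CNOC.Cl
Why: Aminolysis of the ester by the magnesium amide (Weinreb amide formation) is fast at −20 °C and leaves the α-alkoxy stereocentre (future C14) untouched.

Step 2
Reactants: 2 (4S)-N-methoxy-N,2,2-trimethyl-1,3-dioxolane-4-carboxamide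
Product: 3 1-[(4S)-2,2-dimethyl-1,3-dioxolan-4-yl]prop-2-en-1-one
Conditions: CH2=CHMgBr, THF, −20 → 0 °C; inverse quench into cold aq. citric acid
Reagents that add atoms: vinylmagnesium bromide, C=C[Mg]Br
Why: Grignard acylation of a Weinreb amide stops at the ketone because the chelated tetrahedral adduct collapses only on the acidic quench, which also keeps the released amine from adding to the enone.

Step 3
Reactants: 4 2-methylcyclohex-2-en-1-one
Product: 6 [(3R)-2,3-dimethylcyclohex-1-en-1-yl]oxy(trimethyl)silane, via dimethylaluminium enolate 5 (not isolated)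
Conditions: Me3Al, Cu(O2CC4H3S) (copper thiophene-2-carboxylate, 2 mol %), (R,S,S)-BINOL/bis(1-phenylethyl)amine phosphoramidite (4 mol %), Et2O, −30 °C; then TMSOTf, −30 → 0 °C
Reagents that add atoms: trimethylaluminium, C[Al](C)C; trimethylsilyl trifluoromethanesulfonate, C[Si](C)(C)OS(=O)(=O)C(F)(F)F
Why: In this copper-catalysed asymmetric conjugate addition the chiral phosphoramidite–copper complex delivers methyl to one enone face to set C8 (R), and O-silylation stores the regiodefined enolate as the tetrasubstituted silyl enol ether.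

Step 4
Reactants: 6 [(3R)-2,3-dimethylcyclohex-1-en-1-yl]oxy(trimethyl)silane; 3 1-[(4S)-2,2-dimethyl-1,3-dioxolan-4-yl]prop-2-en-1-one
Product: 8 (2S,3R)-2-{3-[(4S)-2,2-dimethyl-1,3-dioxolan-4-yl]-3-oxopropyl}-2,3-dimethylcyclohexan-1-one, via adduct silyl enol ether 7 (not isolated)
Conditions: Sc(OTf)3 (10 mol %), CH2Cl2, −78 → −40 °C; then AcOH/H2O/THF, 0 °C
Reagents that add atoms: none
Why: In this intermolecular Mukaiyama–Michael addition the Lewis-acid-activated vinyl ketone is attacked by C9 of the silyl enol ether on the face anti to the pseudoaxial C8 methyl, forming the C9–C11 bond and the 9S quaternary centre (C20 cis to C17).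

Step 5
Reactants: 8 (2S,3R)-2-{3-[(4S)-2,2-dimethyl-1,3-dioxolan-4-yl]-3-oxopropyl}-2,3-dimethylcyclohexan-1-one
Product: 9 (2S,3R)-2-{(3R)-3-[(4S)-2,2-dimethyl-1,3-dioxolan-4-yl]-3-hydroxybutyl}-2,3-dimethylcyclohexan-1-one
Conditions: MeMgBr (1.2 equiv), THF, −78 °C
Reagents that add atoms: methylmagnesium bromide, C[Mg]Br
Why: In this chelation-controlled Grignard addition (Cram cyclic model) magnesium bridges the C13 carbonyl and the α-dioxolane oxygen, so methyl attacks the face away from C15 to give 13R, while the hindered α-quaternary ring ketone does not react at −78 °C.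

Step 6
Reactants: 9 (2S,3R)-2-{(3R)-3-[(4S)-2,2-dimethyl-1,3-dioxolan-4-yl]-3-hydroxybutyl}-2,3-dimethylcyclohexan-1-one
Product: 10 (2S,3R)-2-{(3R)-3-[(4S)-2,2-dimethyl-1,3-dioxolan-4-yl]-3-[(triethylsilyl)oxy]butyl}-2,3-dimethylcyclohexan-1-one
Conditions: Et3SiOTf, 2,6-lutidine, CH2Cl2, −78 → 0 °C
Reagents that add atoms: triethylsilyl trifluoromethanesulfonate, CC[Si](CC)(CC)OS(=O)(=O)C(F)(F)F
Why: Silyl triflate silylation is strong enough for the tertiary alcohol and removes the alkoxide/hemiketal problem before enolate chemistry at the ring ketone.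

Step 7
Reactants: 10 (2S,3R)-2-{(3R)-3-[(4S)-2,2-dimethyl-1,3-dioxolan-4-yl]-3-[(triethylsilyl)oxy]butyl}-2,3-dimethylcyclohexan-1-one
Product: 12 (5R,6S)-6-{(3R)-3-[(4S)-2,2-dimethyl-1,3-dioxolan-4-yl]-3-[(triethylsilyl)oxy]butyl}-5,6-dimethylcyclohex-1-en-1-yl trifluoromethanesulfonate, via potassium enolate 11 (not isolated)
Conditions: KN(SiMe3)2, THF, −78 °C; then PhNTf2, −78 → 0 °C
Reagents that add atoms: N-phenylbis(trifluoromethanesulfonimide), O=S(=O)(N(c1ccccc1)S(=O)(=O)C(F)(F)F)C(F)(F)F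
Why: Only C5 carries α-hydrogens (C9 is quaternary), so deprotonation and O-triflation give a single enol triflate regioisomer.

Step 8
Reactants: 12 (5R,6S)-6-{(3R)-3-[(4S)-2,2-dimethyl-1,3-dioxolan-4-yl]-3-[(triethylsilyl)oxy]butyl}-5,6-dimethylcyclohex-1-en-1-yl trifluoromethanesulfonate
Product: 13 (5R,6S)-1-ethenyl-5,6-dimethyl-6-{(3R)-3-[(4S)-2,2-dimethyl-1,3-dioxolan-4-yl]-3-[(triethylsilyl)oxy]butyl}cyclohex-1-ene
Conditions: CH2=CHSnBu3, Pd(PPh3)4 (5 mol %), LiCl, THF, 65 °C
Reagents that add atoms: tributyl(vinyl)stannane, C=C[Sn](CCCC)(CCCC)CCCC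
Why: Stille coupling of an enol triflate with a vinylstannane tolerates the neighbouring quaternary carbon and all protecting groups and gives the C2=C1–C10=C5 diene.

Step 9
Reactants: 14 2-methylidenepropane-1,3-diol
Product: 15 2-{[(4-methoxyphenyl)methoxy]methyl}prop-2-en-1-ol
Conditions: Ag2O, PMBCl, CH2Cl2, rt
Reagents that add atoms: 4-methoxybenzyl chloride, COc1ccc(CCl)cc1
Why: Silver-oxide-mediated Williamson etherification monoprotects a symmetrical diol selectively.

Step 10
Reactants: 15 2-{[(4-methoxyphenyl)methoxy]methyl}prop-2-en-1-ol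
Product: 16 2-{[(4-methoxyphenyl)methoxy]methyl}prop-2-enal
Conditions: MnO2, CH2Cl2, rt
Reagents that add atoms: none
Why: MnO2 oxidises the allylic alcohol to the enal without touching the PMB ether.

Step 11
Reactants: 13 (5R,6S)-1-ethenyl-5,6-dimethyl-6-{(3R)-3-[(4S)-2,2-dimethyl-1,3-dioxolan-4-yl]-3-[(triethylsilyl)oxy]butyl}cyclohex-1-ene; 16 2-{[(4-methoxyphenyl)methoxy]methyl}prop-2-enal
Product: 17 (4R,5S,8R,9S,13R,14S)-14,15-(isopropylidenedioxy)-18-[(4-methoxybenzyl)oxy]-13-[(triethylsilyl)oxy]halim-1(10)-en-19-al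
Conditions: Me2AlCl (1.5 equiv), CH2Cl2, −78 → −30 °C
Reagents that add atoms: none
Why: In this Lewis-acid-promoted Diels–Alder reaction the enal adds with ortho regiochemistry (C3 to C2, C4 to C5) and formyl endo (formyl cis to C6, CH2OPMB cis to H-5), to the diene face opposite the pseudoaxial C9 side chain, so H-5 ends cis to C11 and the alkene lands at C1=C10.

Step 12
Reactants: 17 (4R,5S,8R,9S,13R,14S)-14,15-(isopropylidenedioxy)-18-[(4-methoxybenzyl)oxy]-13-[(triethylsilyl)oxy]halim-1(10)-en-19-al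
Product: 18 (4R,5S,8R,9S,13R,14S)-13,14,15-trihydroxy-18-[(4-methoxybenzyl)oxy]halim-1(10)-en-19-al
Conditions: AcOH/H2O/THF (3:1:1), 45 °C
Reagents that add atoms: none
Why: Mild aqueous acid hydrolyses the acetonide and the tertiary silyl ether, while the PMB ether, the non-enolisable aldehyde and the trisubstituted alkene are stable.

Step 13
Reactants: 18 (4R,5S,8R,9S,13R,14S)-13,14,15-trihydroxy-18-[(4-methoxybenzyl)oxy]halim-1(10)-en-19-al
Product: 20 (4S,5S,8R,9S,13R,14S)-18-[(4-methoxybenzyl)oxy]halim-1(10)-ene-13,14,15-triol, via C19 hydrazone 19 (not isolated)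
Conditions: N2H4·H2O, diethylene glycol, 120 °C; then KOH, 195 °C
Reagents that add atoms: none
Why: Wolff–Kishner reduction (Huang–Minlon procedure) turns the hindered, non-enolisable aldehyde into the C19 methyl, and every other group present (alcohols, benzylic ether, isolated alkene) is base-stable.

Step 14
Reactants: 20 (4S,5S,8R,9S,13R,14S)-18-[(4-methoxybenzyl)oxy]halim-1(10)-ene-13,14,15-triol
Product: 21 (4S,5S,8R,9S,13R,14S)-13-hydroxy-18-[(4-methoxybenzyl)oxy]halim-1(10)-ene-14,15-diyl diacetate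
Conditions: Ac2O, pyridine, 0 °C → rt
Reagents that add atoms: acetic anhydride, CC(=O)OC(C)=O
Why: Acetylation without an acyl-transfer catalyst esterifies the primary and secondary hydroxyls and leaves the hindered tertiary 13-OH free.

Step 15
Reactants: 21 (4S,5S,8R,9S,13R,14S)-13-hydroxy-18-[(4-methoxybenzyl)oxy]halim-1(10)-ene-14,15-diyl diacetate
Product: 22 (4S,5S,8R,9S,13R,14S)-13,18-dihydroxyhalim-1(10)-ene-14,15-diyl diacetate
Conditions: DDQ, CH2Cl2/pH 7 buffer, 0 °C
Reagents that add atoms: none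
Why: Oxidative PMB-ether cleavage by DDQ frees the C18 alcohol without affecting acetates, the tertiary alcohol or the unactivated alkene.

Step 16
Reactants: 22 (4S,5S,8R,9S,13R,14S)-13,18-dihydroxyhalim-1(10)-ene-14,15-diyl diacetate
Product: 23 (4S,5S,8R,9S,13R,14S)-14,15-diacetoxy-13-hydroxyhalim-1(10)-en-18-al
Conditions: Dess–Martin periodinane, NaHCO3, CH2Cl2, rt
Reagents that add atoms: none
Why: Dess–Martin oxidation converts the neopentyl primary alcohol to the aldehyde under neutral conditions, and the tertiary alcohol cannot be oxidised.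

Step 17
Reactants: 23 (4S,5S,8R,9S,13R,14S)-14,15-diacetoxy-13-hydroxyhalim-1(10)-en-18-al
Product: 24 (4S,5S,8R,9S,13R,14S)-14,15-diacetoxy-13-hydroxyhalim-1(10)-en-18-oic acid (CNP0224606.1)
Conditions: NaClO2, NaH2PO4, 2-methylbut-2-ene, t-BuOH/H2O, rt
Reagents that add atoms: sodium chlorite, [Na+].[O-]Cl=O
Why: Pinnick oxidation takes the hindered aldehyde to the acid at pH 4, where the acetates survive and the excess alkene scavenger protects the ring double bond from hypochlorite.

**Compound list**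
1 | methyl (4S)-2,2-dimethyl-1,3-dioxolane-4-carboxylate | CC1(C)OC[C@H](O1)C(=O)OC | starting material
2 | (4S)-N-methoxy-N,2,2-trimethyl-1,3-dioxolane-4-carboxamide | CC1(C)OC[C@H](O1)C(=O)N(C)OC | intermediate
3 | 1-[(4S)-2,2-dimethyl-1,3-dioxolan-4-yl]prop-2-en-1-one | CC1(C)OC[C@H](O1)C(=O)C=C | intermediate
4 | 2-methylcyclohex-2-en-1-one | CC1=CCCCC1=O | starting material
5 | dimethylaluminium (3R)-2,3-dimethylcyclohex-1-en-1-olate (not isolated) | CC1=C(O[Al](C)C)CCC[C@H]1C | intermediate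
6 | [(3R)-2,3-dimethylcyclohex-1-en-1-yl]oxy(trimethyl)silane | CC1=C(O[Si](C)(C)C)CCC[C@H]1C | intermediate
7 | (Z)-trimethylsilyl enol ether (C13=C12) of diketone 8 (not isolated) | CC3(C)OC[C@H](O3)/C(O[Si](C)(C)C)=C/C[C@]1(C)C(=O)CCC[C@H]1C | intermediate
8 | (2S,3R)-2-{3-[(4S)-2,2-dimethyl-1,3-dioxolan-4-yl]-3-oxopropyl}-2,3-dimethylcyclohexan-1-one | CC3(C)OC[C@H](O3)C(=O)CC[C@]1(C)C(=O)CCC[C@H]1C | intermediate
9 | (2S,3R)-2-{(3R)-3-[(4S)-2,2-dimethyl-1,3-dioxolan-4-yl]-3-hydroxybutyl}-2,3-dimethylcyclohexan-1-one | CC3(C)OC[C@H](O3)[C@](C)(O)CC[C@]1(C)C(=O)CCC[C@H]1C | intermediate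
10 | triethylsilyl ether of 9 at the tertiary hydroxyl | CC3(C)OC[C@H](O3)[C@](C)(O[Si](CC)(CC)CC)CC[C@]1(C)C(=O)CCC[C@H]1C | intermediate
11 | potassium enolate of 10 (C10–O, C10=C5; not isolated) | CC3(C)OC[C@H](O3)[C@](C)(O[Si](CC)(CC)CC)CC[C@]1(C)C([O-])=CCC[C@H]1C.[K+] | intermediate
12 | (5R,6S)-6-{(3R)-3-[(4S)-2,2-dimethyl-1,3-dioxolan-4-yl]-3-[(triethylsilyl)oxy]butyl}-5,6-dimethylcyclohex-1-en-1-yl trifluoromethanesulfonate | CC3(C)OC[C@H](O3)[C@](C)(O[Si](CC)(CC)CC)CC[C@]1(C)C(OS(=O)(=O)C(F)(F)F)=CCC[C@H]1C | intermediate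
13 | (5R,6S)-1-ethenyl-5,6-dimethyl-6-{(3R)-3-[(4S)-2,2-dimethyl-1,3-dioxolan-4-yl]-3-[(triethylsilyl)oxy]butyl}cyclohex-1-ene | CC3(C)OC[C@H](O3)[C@](C)(O[Si](CC)(CC)CC)CC[C@]1(C)C(C=C)=CCC[C@H]1C | intermediate
14 | 2-methylidenepropane-1,3-diol | C=C(CO)CO | starting material
15 | 2-{[(4-methoxyphenyl)methoxy]methyl}prop-2-en-1-ol | C=C(CO)COCc1ccc(OC)cc1 | intermediate
16 | 2-{[(4-methoxyphenyl)methoxy]methyl}prop-2-enal | C=C(C=O)COCc1ccc(OC)cc1 | intermediate
17 | (4R,5S,8R,9S,13R,14S)-14,15-(isopropylidenedioxy)-18-[(4-methoxybenzyl)oxy]-13-[(triethylsilyl)oxy]halim-1(10)-en-19-al | CC3(C)OC[C@H](O3)[C@](C)(O[Si](CC)(CC)CC)CC[C@]1(C)C2=CCC[C@](C=O)(COCc4ccc(OC)cc4)[C@H]2CC[C@H]1C | intermediate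
18 | (4R,5S,8R,9S,13R,14S)-13,14,15-trihydroxy-18-[(4-methoxybenzyl)oxy]halim-1(10)-en-19-al | OC[C@H](O)[C@](C)(O)CC[C@]1(C)C2=CCC[C@](C=O)(COCc3ccc(OC)cc3)[C@H]2CC[C@H]1C | intermediate
19 | (E)-hydrazone of aldehyde 18 at C19 (not isolated) | OC[C@H](O)[C@](C)(O)CC[C@]1(C)C2=CCC[C@](/C=N/N)(COCc3ccc(OC)cc3)[C@H]2CC[C@H]1C | intermediate
20 | (4S,5S,8R,9S,13R,14S)-18-[(4-methoxybenzyl)oxy]halim-1(10)-ene-13,14,15-triol | OC[C@H](O)[C@](C)(O)CC[C@]1(C)C2=CCC[C@](C)(COCc3ccc(OC)cc3)[C@H]2CC[C@H]1C | intermediate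
21 | (4S,5S,8R,9S,13R,14S)-13-hydroxy-18-[(4-methoxybenzyl)oxy]halim-1(10)-ene-14,15-diyl diacetate | CC(=O)OC[C@H](OC(C)=O)[C@](C)(O)CC[C@]1(C)C2=CCC[C@](C)(COCc3ccc(OC)cc3)[C@H]2CC[C@H]1C | intermediate
22 | (4S,5S,8R,9S,13R,14S)-13,18-dihydroxyhalim-1(10)-ene-14,15-diyl diacetate | CC(=O)OC[C@H](OC(C)=O)[C@](C)(O)CC[C@]1(C)C2=CCC[C@](C)(CO)[C@H]2CC[C@H]1C | intermediate
23 | (4S,5S,8R,9S,13R,14S)-14,15-diacetoxy-13-hydroxyhalim-1(10)-en-18-al | CC(=O)OC[C@H](OC(C)=O)[C@](C)(O)CC[C@]1(C)C2=CCC[C@](C)(C=O)[C@H]2CC[C@H]1C | intermediate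
24 | (4S,5S,8R,9S,13R,14S)-14,15-diacetoxy-13-hydroxyhalim-1(10)-en-18-oic acid | CC(=O)OC[C@H](OC(C)=O)[C@](C)(O)CC[C@]1(C)C2=CCC[C@](C)(C(=O)O)[C@H]2CC[C@H]1C | target

**Step count**
Total: 17 steps. Longest linear sequence: 14 steps (1 → 2 → 3 → 8 → 9 → 10 → 12 → 13 → 17 → 18 → 20 → 21 → 22 → 23 → 24).

**Three steps most likely to fail**

Step 11 (Diels–Alder). The risks are facial selectivity across the C9 quaternary centre (the H-5 epimer series) and low reactivity of a hindered diene towards an α-substituted enal. The fallback sets out from 16 (used with 13) and comes back at 18. Enal 16 is converted with 1,2-bis(trimethylsilyloxy)ethane and catalytic TMSOTf (CH2Cl2, −78 °C) into 2-{3-[(4-methoxybenzyl)oxy]prop-1-en-2-yl}-1,3-dioxolane F1. One equivalent of TMSOTf at −90 °C opens it to an alkoxyallyl cation, which adds to diene 13 in an ionic Diels–Alder reaction far below the temperature of the neutral process (more reactive and more face- and endo-selective dienophile). This gives the C19 ethylene acetal of 17, cycloadduct acetal F2. Treatment with 1 M HCl/THF cleaves acetal, acetonide and silyl ether together and delivers 18.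

Step 4 (Mukaiyama–Michael). The risks are forming a quaternary C–C bond next to a tertiary centre and using a polymerisable, acid- and base-sensitive α′-alkoxy vinyl ketone. The fallback sets out from 2 and 6 and comes back at 8. Weinreb amide 2 is acylated with [1-(trimethylsilyl)vinyl]magnesium bromide to 1-[(4S)-2,2-dimethyl-1,3-dioxolan-4-yl]-2-(trimethylsilyl)prop-2-en-1-one F3. Silyl enol ether 6 is cleaved with MeLi (THF, 0 °C) to lithium (3R)-2,3-dimethylcyclohex-1-en-1-olate F4. This enolate adds to the α-silyl enone at −78 °C in an aprotic enolate Michael addition; the silyl group stabilises the new enolate against polymerisation and proton transfer. The product is the α-silyl diketone F5 (both epimers at the silyl-bearing carbon). KF in MeOH/H2O removes the silyl group and gives 8.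

Step 3 (asymmetric conjugate addition and trapping). The risks are insufficient ee with a 2-substituted enone and incomplete O-silylation of the aluminium enolate. The fallback sets out from 4 and comes back at 8. Me2CuLi/Me3SiCl (THF, −78 °C, then Et3N) gives the racemic silyl enol ether, that is 6 together with its enantiomer [(3S)-2,3-dimethylcyclohex-1-en-1-yl]oxy(trimethyl)silane F6. Step 4 with enantiopure 3 then gives 8 and, through the diastereomeric adduct silyl enol ether F7, the (2R,3S)-ring diastereomer of 8, diketone F8. This diastereomer is removed by chromatography, or by crystallisation after step 5, so resolution by the enantiopure side-chain fragment replaces asymmetric catalysis. The same separation removes the minor ring enantiomer whenever step 3 gives incomplete ee.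

Further compounds
F1 | step 11 | 2-{3-[(4-methoxyphenyl)methoxy]prop-1-en-2-yl}-1,3-dioxolane | C=C(COCc1ccc(OC)cc1)C1OCCO1
F2 | step 11 | (4R,5S,8R,9S,13R,14S)-19,19-(ethylenedioxy)-14,15-(isopropylidenedioxy)-18-[(4-methoxybenzyl)oxy]-13-[(triethylsilyl)oxy]halim-1(10)-ene | CC3(C)OC[C@H](O3)[C@](C)(O[Si](CC)(CC)CC)CC[C@]1(C)C2=CCC[C@](C4OCCO4)(COCc5ccc(OC)cc5)[C@H]2CC[C@H]1C
F3 | step 4 | 1-[(4S)-2,2-dimethyl-1,3-dioxolan-4-yl]-2-(trimethylsilyl)prop-2-en-1-one | CC1(C)OC[C@H](O1)C(=O)C(=C)[Si](C)(C)C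
F4 | step 4 | lithium (3R)-2,3-dimethylcyclohex-1-en-1-olate | CC1=C([O-])CCC[C@H]1C.[Li+]
F5 | step 4 | (2S,3R)-2-{3-[(4S)-2,2-dimethyl-1,3-dioxolan-4-yl]-3-oxo-2-(trimethylsilyl)propyl}-2,3-dimethylcyclohexan-1-one (epimers at the silyl-bearing carbon) | CC3(C)OC[C@H](O3)C(=O)C([Si](C)(C)C)C[C@]1(C)C(=O)CCC[C@H]1C
F6 | step 3 | [(3S)-2,3-dimethylcyclohex-1-en-1-yl]oxy(trimethyl)silane | CC1=C(O[Si](C)(C)C)CCC[C@@H]1C
F7 | step 3 | (Z)-trimethylsilyl enol ether (C13=C12) of diketone F8 | CC3(C)OC[C@H](O3)/C(O[Si](C)(C)C)=C/C[C@@]1(C)C(=O)CCC[C@@H]1C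
F8 | step 3 | (2R,3S)-2-{3-[(4S)-2,2-dimethyl-1,3-dioxolan-4-yl]-3-oxopropyl}-2,3-dimethylcyclohexan-1-one | CC3(C)OC[C@H](O3)C(=O)CC[C@@]1(C)C(=O)CCC[C@@H]1C
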